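**Retrosynthetic overview**
- Ring A is numbered C-1 to C-6: C-1 carries the ester carbonyl, C-2 and C-4 the hydroxyls and C-6 the undecyl chain. Two hydrogens up, this is a 2,4-dioxo-6-undecylcyclohexane-1-carboxylate, so the target is reached by debenzylation of ring B and dehydrogenation of that dione.
- The saturated ring A is cut between C-3 and C-4 (Dieckmann) to an acyclic 2-acetyl-3-undecylglutarate. The crowded, doubly ortho-substituted ester C–O bond is therefore made earlier, on an unhindered acetoacetate.
- The glutarate comes from Michael addition of the acetoacetate of the chiral alcohol to methyl (E)-tetradec-2-enoate (Horner–Wadsworth–Emmons from dodecanal).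
- The alcohol comes from (R)-2-propyloxirane and a hex-5-enyl Grignard reagent, then hydroboration and B-alkyl Suzuki coupling with benzyl-protected 5-bromoresorcinol.
- Ring order: ring B is bought; ring A is closed in saturated form in the key step and aromatised afterwards. The only stereocentre comes from the epoxide.

Key step: step 7

Remark: ring B is the 3,5-dioxygenated phenyl ring. Compounds 16–18 are drawn as keto forms and as mixtures at every sp3 centre other than the carbinol carbon; those centres become sp2 in step 8, and 17 should exist largely as an enol.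

**Step 1**
Reactants: 1 (R)-2-propyloxirane; 2 6-bromohex-1-ene
Product: 4 (R)-undec-10-en-4-ol, via hex-5-en-1-ylmagnesium bromide 3 (not isolated)
Conditions: Mg, THF, rt to 40 °C; then CuI (10 mol%), 1, THF, −30 → 0 °C; aq NH4Cl
Reagents that add atoms: none
Why: Copper-catalysed Grignard opening of a terminal epoxide proceeds by SN2 attack at the unsubstituted carbon, so the C–O bond of the stereocentre is never broken and the R configuration of 1 passes unchanged into 4.

**Step 2**
Reactants: 5 5-bromobenzene-1,3-diol
Product: 6 1,3-bis(benzyloxy)-5-bromobenzene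
Conditions: BnBr (2.2 equiv), K2CO3, DMF, 60 °C
Reagents that add atoms: benzyl bromide, BrCc1ccccc1
Why: Williamson ether synthesis of both phenols with a reactive benzylic halide under carbonate conditions should be clean, the aryl bromide being inert.

**Step 3**
Reactants: 4 (R)-undec-10-en-4-ol; 6 1,3-bis(benzyloxy)-5-bromobenzene
Product: 8 (8R)-1-[3,5-bis(benzyloxy)phenyl]undecan-8-ol, via bis-borylated alkylborane 7 (not isolated)
Conditions: 9-BBN (2.2 equiv), THF, 0 °C → rt; then 6, Pd(dppf)Cl2 (3 mol%), 3 M aq NaOH, THF, 65 °C
Reagents that add atoms: none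
Why: Anti-Markovnikov hydroboration of the terminal alkene followed by B-alkyl Suzuki–Miyaura coupling with the aryl bromide forms the aryl–CH2 bond, the second equivalent of 9-BBN being taken up by the hydroxyl as an O–B bond that the aqueous base hydrolyses, and the carbinol stereocentre takes no part.

**Step 4**
Reactants: 8 (8R)-1-[3,5-bis(benzyloxy)phenyl]undecan-8-ol; 9 2,2,6-trimethyl-4H-1,3-dioxin-4-one
Product: 11 (8R)-1-[3,5-bis(benzyloxy)phenyl]undecan-8-yl 3-oxobutanoate, via acetylketene 10 (not isolated)
Conditions: xylenes, 130 °C, acetone distilled off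
Reagents that add atoms: none
Why: Thermal retro-[4+2] fragmentation of the dioxinone releases acetylketene, which acylates the secondary alcohol on oxygen under neutral conditions (acetoacetylation), so the configuration at the carbinol carbon is retained.

**Step 5**
Reactants: 12 dodecanal; 13 trimethyl phosphonoacetate
Product: 15 methyl (E)-tetradec-2-enoate, via sodium phosphonoacetate carbanion 14 (not isolated)
Conditions: NaH, THF, 0 °C; then 12, 0 °C → rt
Reagents that add atoms: none
Why: Horner–Wadsworth–Emmons olefination of an unbranched aldehyde with a stabilised phosphonate anion should give the E enoate, whose geometry is in any case lost in step 6.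

**Step 6**
Reactants: 11 (8R)-1-[3,5-bis(benzyloxy)phenyl]undecan-8-yl 3-oxobutanoate; 15 methyl (E)-tetradec-2-enoate
Product: 16 1-{(8R)-1-[3,5-bis(benzyloxy)phenyl]undecan-8-yl} 5-methyl 2-acetyl-3-undecylpentanedioate (diastereomer mixture)
Conditions: KOt-Bu (0.2 equiv), t-BuOH/THF, rt → 40 °C; AcOH quench
Reagents that add atoms: none
Why: Base-catalysed Michael addition, in which the doubly stabilised acetoacetate enolate adds to the β-carbon of the enoate and the adduct enolate is reprotonated by t-BuOH, so a substoichiometric amount of a hindered, non-transesterifying base suffices and ring closure is held back, while the two new stereocentres form without control because both are removed in step 8.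

**Step 7**
Reactants: 16 1-{(8R)-1-[3,5-bis(benzyloxy)phenyl]undecan-8-yl} 5-methyl 2-acetyl-3-undecylpentanedioate
Product: 17 (8R)-1-[3,5-bis(benzyloxy)phenyl]undecan-8-yl 2,4-dioxo-6-undecylcyclohexane-1-carboxylate (mixture of ring diastereomers)
Conditions: KOt-Bu (2.2 equiv), THF/t-BuOH, 0 → 60 °C; then 1 M HCl, 0 °C
Reagents that add atoms: none
Why: Excess KOt-Bu first converts 16 into its β-keto ester enolate, and proton exchange through t-BuOH keeps a small stationary share of the acetyl-methyl enolate, which adds to the methyl ester carbonyl and expels methoxide to form the bond between C-3 and C-4; the ring product, a vinylogous acid, is deprotonated at once, and this pulls the equilibria forward. The closest known reaction is the Dieckmann (intramolecular Claisen) condensation that completes the Michael–Dieckmann synthesis of dihydroresorcylates from acetoacetates and crotonates. Ring A closes in the 6-(enolendo)-exo-trig mode, since both carbons of the methyl-ketone enolate lie in the new ring and the ester C=O is exocyclic to it. No stereocentre needs control: C-6 is a mixture from step 6, C-1 is epimerisable, both become sp2 in step 8, and the carbinol centre lies outside the reacting system. The step needs chemoselectivity among three acidic sites and two esters, and the substrate secures it because only the methyl-ketone enolate and the methyl ester can meet in a six-membered ring (every other pairing would give a four-membered ring), while the chiral ester is part of the delocalised enolate and tert-butoxide is too hindered to transesterify.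

**Step 8**
Reactants: 17 (8R)-1-[3,5-bis(benzyloxy)phenyl]undecan-8-yl 2,4-dioxo-6-undecylcyclohexane-1-carboxylate
Product: 19 (8R)-1-[3,5-bis(benzyloxy)phenyl]undecan-8-yl 2,4-dihydroxy-6-undecylbenzoate, via 3-bromo dione 18 (not isolated)
Conditions: Br2 (1.0 equiv), DMF, 0 °C; then 80 °C
Reagents that add atoms: none
Why: Bromination–dehydrobromination, the reaction known for aromatising 6-alkyl-2,4-dioxocyclohexanecarboxylates to 6-alkyl-β-resorcylates: the dione enol should take up the single equivalent of bromine at C-3 faster than ring B does in DMF at 0 °C, and on warming enolisation toward C-5, loss of HBr and tautomerisation should give the resorcinol.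

**Step 9**
Reactants: 19 (8R)-1-[3,5-bis(benzyloxy)phenyl]undecan-8-yl 2,4-dihydroxy-6-undecylbenzoate
Product: 20 (8R)-1-(3,5-dihydroxyphenyl)undecan-8-yl 2,4-dihydroxy-6-undecylbenzoate (CNP0146287.1)
Conditions: H2 (1 atm), 10% Pd/C, EtOAc/MeOH, rt
Reagents that add atoms: none
Why: Catalytic hydrogenolysis should cleave the two aryl benzyl ethers, while the ester of the non-benzylic secondary alcohol and both aromatic rings are untouched, so the R centre is preserved.

**Compound list**
1 | (R)-2-propyloxirane | CCC[C@@H]1CO1 | starting material
2 | 6-bromohex-1-ene | C=CCCCCBr | starting material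
3 | hex-5-en-1-ylmagnesium bromide | C=CCCCC[Mg]Br | intermediate
4 | (R)-undec-10-en-4-ol | CCC[C@@H](O)CCCCCC=C | intermediate
5 | 5-bromobenzene-1,3-diol | Oc1cc(O)cc(Br)c1 | starting material
6 | 1,3-bis(benzyloxy)-5-bromobenzene | Brc1cc(OCc2ccccc2)cc(OCc2ccccc2)c1 | intermediate
7 | 9-[(8R)-8-(9-borabicyclo[3.3.1]nonan-9-yloxy)undecyl]-9-borabicyclo[3.3.1]nonane | CCC[C@@H](OB1C2CCCC1CCC2)CCCCCCCB1C2CCCC1CCC2 | intermediate
8 | (8R)-1-[3,5-bis(benzyloxy)phenyl]undecan-8-ol | CCC[C@@H](O)CCCCCCCc1cc(OCc2ccccc2)cc(OCc2ccccc2)c1 | intermediate
9 | 2,2,6-trimethyl-4H-1,3-dioxin-4-one | CC1=CC(=O)OC(C)(C)O1 | starting material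
10 | acetylketene (3-oxobut-1-en-1-one) | CC(=O)C=C=O | intermediate
11 | (8R)-1-[3,5-bis(benzyloxy)phenyl]undecan-8-yl 3-oxobutanoate | CC(=O)CC(=O)O[C@H](CCC)CCCCCCCc1cc(OCc2ccccc2)cc(OCc2ccccc2)c1 | intermediate
12 | dodecanal | CCCCCCCCCCCC=O | starting material
13 | trimethyl phosphonoacetate | COC(=O)CP(=O)(OC)OC | starting material
14 | sodium salt of the trimethyl phosphonoacetate carbanion | [Na+].COC(=O)[CH-]P(=O)(OC)OC | intermediate
15 | methyl (E)-tetradec-2-enoate | CCCCCCCCCCC/C=C/C(=O)OC | intermediate
16 | 1-{(8R)-1-[3,5-bis(benzyloxy)phenyl]undecan-8-yl} 5-methyl 2-acetyl-3-undecylpentanedioate (diastereomer mixture) | CCCCCCCCCCCC(CC(=O)OC)C(C(C)=O)C(=O)O[C@H](CCC)CCCCCCCc1cc(OCc2ccccc2)cc(OCc2ccccc2)c1 | intermediate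
17 | (8R)-1-[3,5-bis(benzyloxy)phenyl]undecan-8-yl 2,4-dioxo-6-undecylcyclohexane-1-carboxylate (mixture of ring diastereomers) | CCCCCCCCCCCC1CC(=O)CC(=O)C1C(=O)O[C@H](CCC)CCCCCCCc1cc(OCc2ccccc2)cc(OCc2ccccc2)c1 | intermediate
18 | (8R)-1-[3,5-bis(benzyloxy)phenyl]undecan-8-yl 3-bromo-2,4-dioxo-6-undecylcyclohexane-1-carboxylate | CCCCCCCCCCCC1CC(=O)C(Br)C(=O)C1C(=O)O[C@H](CCC)CCCCCCCc1cc(OCc2ccccc2)cc(OCc2ccccc2)c1 | intermediate
19 | (8R)-1-[3,5-bis(benzyloxy)phenyl]undecan-8-yl 2,4-dihydroxy-6-undecylbenzoate | CCCCCCCCCCCc1cc(O)cc(O)c1C(=O)O[C@H](CCC)CCCCCCCc1cc(OCc2ccccc2)cc(OCc2ccccc2)c1 | intermediate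
20 | (8R)-1-(3,5-dihydroxyphenyl)undecan-8-yl 2,4-dihydroxy-6-undecylbenzoate | CCCCCCCCCCCc1cc(O)cc(O)c1C(=O)O[C@H](CCC)CCCCCCCc1cc(O)cc(O)c1 | target

**Step count**
Total steps: 9. Longest linear sequence: 7 steps (1, 3, 4, 6, 7, 8, 9).

**Steps most likely to fail**

Step 7 (key step). The closure may be slower than retro-Michael cleavage back to the two components, than base-induced loss of the acetyl group, or than attack at the chiral ester; the methoxide set free may also begin to exchange the chiral ester. The fallback sets out from alcohol 8 and dodecanal 12 and rejoins the route at 17, closing ring A between C-2 and C-3 instead of between C-3 and C-4. Acylation of 8 with methyl 3-chloro-3-oxopropanoate (pyridine, CH2Cl2, 0 °C) would give the mixed malonate (8R)-1-[3,5-bis(benzyloxy)phenyl]undecan-8-yl methyl propanedioate F1. Wittig olefination of 12 with 1-(triphenylphosphoranylidene)propan-2-one (toluene, 80 °C) would give (E)-pentadec-3-en-2-one F2. With KOt-Bu in t-BuOH/THF, F1 should add to F2 to give the keto diester 1-{(8R)-1-[3,5-bis(benzyloxy)phenyl]undecan-8-yl} 3-methyl 2-(2-oxopentadecan-4-yl)propanedioate F3. In the same flask the ketone-methyl enolate of F3 should attack the less hindered methyl ester and, after acidification, give 17. This is the malonate–enone Michael–Claisen sequence known from olivetolate syntheses. Its weak point is attack on the wrong malonate ester, which would release recoverable 8.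

Step 8. Bromine may be passed on to the electron-rich ring B instead of being lost as HBr, and the HBr formed may begin to cleave the benzyl ethers. A stray aryl bromide would still be removed reductively in step 9, so the real danger is incomplete aromatisation. The fallback sets out from 17 and rejoins at 19 with no halogen at all: aerobic dehydrogenation with Pd(OCOCF3)2 (5 mol%), 2-(dimethylamino)pyridine, TsOH and O2 (1 atm) in DMSO at 80 °C. The enol of 17 is a 3-hydroxycyclohex-2-enone, the substrate type for which this cyclohexenone-to-phenol method is known; a palladium enolate at C-5 should undergo β-hydride elimination toward C-6 and the product should tautomerise to the resorcinol. No compound outside the list is made (F0).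

Step 6. Addition to the β-alkyl enoate may be slow or reverse. Early ring closure would also give the acidic dione, which neutralises the catalytic base and stalls the addition. The fallback sets out from 11 and 12 and rejoins at 16, reversing the polarity of the C–C bond formation. Knoevenagel condensation of 11 with 12 (piperidine/AcOH cat., CH2Cl2, 0 °C, molecular sieves) would give the alkylidene acetoacetate (8R)-1-[3,5-bis(benzyloxy)phenyl]undecan-8-yl 2-acetyltetradec-2-enoate F4. Mukaiyama–Michael addition of 1-(tert-butyldimethylsilyloxy)-1-methoxyethene to F4 (Sc(OTf)3 10 mol%, CH2Cl2, −78 → 0 °C, then dilute HCl) should deliver 16. Here a strongly activated acceptor replaces the sluggish enoate.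

**Further compounds**
F1 | step 7 | (8R)-1-[3,5-bis(benzyloxy)phenyl]undecan-8-yl methyl propanedioate | COC(=O)CC(=O)O[C@H](CCC)CCCCCCCc1cc(OCc2ccccc2)cc(OCc2ccccc2)c1
F2 | step 7 | (E)-pentadec-3-en-2-one | CCCCCCCCCCC/C=C/C(C)=O
F3 | step 7 | 1-{(8R)-1-[3,5-bis(benzyloxy)phenyl]undecan-8-yl} 3-methyl 2-(2-oxopentadecan-4-yl)propanedioate (diastereomer mixture) | CCCCCCCCCCCC(CC(C)=O)C(C(=O)OC)C(=O)O[C@H](CCC)CCCCCCCc1cc(OCc2ccccc2)cc(OCc2ccccc2)c1
F0 | step 8 | none | none
F4 | step 6 | (8R)-1-[3,5-bis(benzyloxy)phenyl]undecan-8-yl 2-acetyltetradec-2-enoate (E/Z mixture) | CCCCCCCCCCCC=C(C(C)=O)C(=O)O[C@H](CCC)CCCCCCCc1cc(OCc2ccccc2)cc(OCc2ccccc2)c1
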